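Two questions stand on this flask: how much product it holds at 8.0 min, and how near saturation its dissolved gas then is.

| setting | maple | larch | flask |
|---|---|---|---|
| substrate | 0.025 M | 0.10 M | 0.050 M |
| gas phase | 5.8 mM (held) | 5.8 mM (held) | 5.8 mM (held) |
| free catalyst | 0.058 mol% | 0.058 mol% | 0.058 mol% |
| remark | run made earlier | run made earlier |  |
| time |  |  | 8.0 min |

| run | time / min | product / % |
|---|---|---|
| maple | 0.500 | 2 |
| maple | 0.833 | 5 |
| maple | 1.33 | 11 |
| maple | 2.00 | 12 |
| maple | 3.00 | 24 |
| maple | 4.00 | 30 |
| maple | 6.00 | 38 |
| larch | 0.500 | 4 |
| larch | 0.833 | 5 |
| larch | 1.33 | 12 |
| larch | 2.00 | 16 |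
| larch | 3.00 | 24 |
| larch | 4.00 | 30 |
| larch | 6.00 | 44 |

(scatter of a reading: 1.5 percentage points)

* the product standing at 8.0 min, as a percentage of the substrate charged
* concentration of dissolved gas in solution at 8.0 min, in percent of saturation

- what was read earlier has a scatter of 1.5 percentage points, one standard deviation
- at the start none of the gas phase is in solution

The maple and larch percentages look alike, although the larch run holds 4.00 times the substrate and, at the same loading, that factor more free catalyst. I replace each curve by its mean time constant, the pseudo-first-order lifetime of substrate: reading time divided by the negative logarithm of the fraction of substrate left. At 6.00 min this reads 12.6 min for maple and 10.3 min for larch, each with the scatter of its reading.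

I assume two terms in series: at the held loading, a catalyst term falling with the substrate charge and a gas-supply term rising with it. These two readings give a catalyst term of 10.6 min and a gas-supply term of 1.92 min at the maple charge. This flask has 2.00 times that substrate charge, so I take its mean time constant up to 8.0 min as 9.16 min.

That gives me 58.2% product. The gas term's share of the time constant, 42.0%, is my mean shortfall of dissolved gas. I scale it by the final rate, 0.626 of the mean rate, which gives 73.7% of saturation.

The forecast says 50% and 98%, expecting the flask to “follow the same curve”.

The flask gives 56.0% and 83.7%.

    gas phase ⇌ dissolved gas, rate k1*(csat - [dissolved gas]) (kL = 1.80 min⁻¹)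
    substrate + dissolved gas + free catalyst → free catalyst + product (k = 37000 L² mol⁻² s⁻¹)
    free catalyst → spent catalyst (k = 0.190 min⁻¹)

At 8.00 min the flask's free catalyst stands at 21.9% of its charge. Its product corresponds to a mean time constant of 9.74 min, longer than my 9.16 min. The same flask read at 15 min would hold 80.6% product on my time constant; computed, it holds 66.9%, with free catalyst at 5.78%.

The numbers in the tables come from a simulation from invented constants, noise included.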